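**Direct plan and its weak points**

A direct plan would make the (R)-4-phenyl-dihydrocoumarin A1 by carbene-catalysed annulation of a symmetric phenol with an enal, acylate it with a tigloyl group and demethylate to the ortho-hydroxy enone A2, mask that phenol as the 1,1-dimethylallyl ether A3, switch the lactone into the chromanone acid A4 by hydroxide opening and base-mediated oxa-Michael closure, and finish with a thermal Claisen shift of the allyl group to C6.
- The lactone-to-chromanone ring switch would be the weakest step. It would have to create C2 and the less stable cis C3 by amine-controlled conjugate addition and kinetic protonation, beside a free carboxylic acid, while the product can epimerise or reopen under the same basic conditions.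
- The Friedel–Crafts tigloylation with in situ ether cleavage would be weak. It would depend on C8 over C6 selectivity, and AlCl3 can drive ortho-hydroxy tigloyl ketones on to racemic chromanones or add HCl to the enone.
- The closing Claisen rearrangement would be weak. It would heat the finished acid, with its epimerisable cis-2,3-dimethylchromanone, to 105 °C in the last step.

**Retrosynthetic overview of the new route**

- The O1–C2–C3–C4 segment of the pyranone ring, with its cis methyls at C2 (S) and C3 (R), would be taken whole from tert-butyl (R)-3-hydroxybutanoate: methylation sets C3, Mitsunobu inversion sets C2 and forms O1–C2. The key disconnection is then C4–C4a, an intramolecular Friedel–Crafts acylation onto the threefold-symmetric phloroglucinol ring.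
- Ring order: the pyranone closes first, two steps from commercial material. A temporary lactone on O7/C8 follows (carbene-catalysed annulation with cinnamaldehyde sets the benzylic centre); it is opened at the end, when O7 is methylated and the acid released.
- Regiochemistry would come from symmetry and chelation: the ring closure has two equivalent sites; iodine between the two hydroxyls (C6) blocks that carbon for the annulation and is then exchanged for prenyl by Stille coupling; the chelated 5-OH stays free throughout.
- Weak steps avoided by design: no tigloyl enone and no AlCl3; C2/C3 are never made by conjugate addition or kinetic protonation; no lactone-to-chromanone switch; no thermal sigmatropic step.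

Key step: step 3

Assumption: the (5aR,10bS) antipode of the aminoindanol-derived N-mesityl triazolium salt is taken to give the (R) benzylic centre in the annulation of cinnamaldehyde with a phenol; if the sense proves opposite, the (5aS,10bR) salt would be used.

**Route**

Step 1
Reactants: 1 tert-butyl (R)-3-hydroxybutanoate
Product: 2 tert-butyl (2R,3R)-3-hydroxy-2-methylbutanoate
Conditions: LiN(i-Pr)2 (2.2 equiv), THF, −78 → −20 °C; CH3I (1.5 equiv), DMPU, −78 → 0 °C; aq. NH4Cl
Reagents that add atoms: iodomethane, CI
Why: Fráter–Seebach alkylation: the lithium-chelated alkoxide–enolate dianion should take up the methyl group on the face opposite the C3 methyl and so give the anti (2R,3R) ester (the future C3 of the chromanone) under substrate control, the carbinol centre being untouched.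

Step 2
Reactants: 2 tert-butyl (2R,3R)-3-hydroxy-2-methylbutanoate; 3 phloroglucinol (benzene-1,3,5-triol)
Product: 4 tert-butyl (2R,3S)-3-(3,5-dihydroxyphenoxy)-2-methylbutanoate
Conditions: 3 (3.0 equiv), PPh3 (1.3 equiv), diisopropyl azodicarboxylate (1.3 equiv), THF, 0 → 23 °C
Reagents that add atoms: none
Why: Mitsunobu etherification: the acidic phenol should displace the activated alcohol with SN2 inversion, turning the (3R) carbinol into the (3S) aryl ether that becomes C2 (S) and forming the O1–C2 bond; the three hydroxyls of 3 are equivalent, so only mono- against bis-alkylation has to be held by the excess of 3, and the bulky tert-butyl ester hinders elimination to the tiglate.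

Step 3
Reactants: 4 tert-butyl (2R,3S)-3-(3,5-dihydroxyphenoxy)-2-methylbutanoate
Product: 6 (2S,3R)-5,7-dihydroxy-2,3-dimethylchroman-4-one, via free acid 5 (not isolated)
Conditions: CF3CO2H/CH2Cl2 1:2, Et3SiH (2 equiv), 0 → 23 °C, evaporate; P2O5/CH3SO3H (1:10 w/w), 23 °C, 1 h; ice–water
Reagents that add atoms: none
Why: Acid first removes the tert-butyl group (the cation is reduced by Et3SiH so that it cannot alkylate the ring), then P2O5/CH3SO3H turns acid 5 into a mixed anhydride or acylium ion that attacks the ring carbon ortho to the ether oxygen and is deprotonated to the ketone, an intramolecular Friedel–Crafts acylation that forms C4–C4a. The closest known reaction is the cyclisation of 3-aryloxypropanoic and 3-aryloxybutanoic acids to chroman-4-ones, a type documented to proceed without loss of a C2 stereocentre. The pyranone ring closes by 6-exo attack of the ring carbon on the acyl carbon. No stereocentre is formed: C2 (S) and C3 (R) come from 4 with no bond to either broken, so the cis relationship is the one fixed in steps 1 and 2. The step needs regioselectivity and retention of the cis pair; the first is secured by symmetry, since both carbons ortho to the ether oxygen of the 3,5-dihydroxyphenyl ring are equivalent and the third ring carbon cannot be reached by the three-atom tether, the second by the short contact at 23 °C and by the strong hydrogen bond of the new 5-OH to the ketone. The same event differentiates the three oxygens of phloroglucinol into the ring ether O1, the chelated 5-OH and the free, more acidic 7-OH.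

Step 4
Reactants: 6 (2S,3R)-5,7-dihydroxy-2,3-dimethylchroman-4-one
Product: 7 (2S,3R)-5,7-dihydroxy-6-iodo-2,3-dimethylchroman-4-one
Conditions: iodine (1.05 equiv), NaHCO3 (1.5 equiv), THF/H2O 1:1, 0 °C, 30 min; aq. Na2S2O3
Reagents that add atoms: iodine, II
Why: Electrophilic iodination of the phenoxide under bicarbonate: C6 lies between the two hydroxyls and ortho to the chelated 5-OH, the position that resorcinols iodinate under these conditions (2-iodoresorcinol) and the one whose substitution keeps the hydrogen-bonded enol–ketone conjugation intact, so that C6 should be blocked selectively and carry the handle for the prenyl group, while mildly basic water at 0 °C should leave C2 and C3 alone.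

Step 5
Reactants: 7 (2S,3R)-5,7-dihydroxy-6-iodo-2,3-dimethylchroman-4-one; 8 (E)-cinnamaldehyde
Product: 9 (2S,3R,10R)-5-hydroxy-6-iodo-2,3-dimethyl-10-phenyl-2,3,9,10-tetrahydro-4H,8H-pyrano[2,3-f]chromene-4,8-dione (the 4-phenyl-dihydrocoumarin lactone fused through O7 and C8 of the chromanone)
Conditions: 8 (1.5 equiv), (5aR,10bS)-2-mesityl-5a,10b-dihydro-4H,6H-indeno[2,1-b][1,2,4]triazolo[4,3-d][1,4]oxazin-2-ium tetrafluoroborate (10 mol%), 3,3',5,5'-tetra-tert-butyldiphenoquinone (1.2 equiv), K2CO3 (0.5 equiv), 4 Å MS, toluene/THF 4:1, 23 °C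
Reagents that add atoms: none
Why: Oxidative N-heterocyclic carbene catalysis turns 8 into the cinnamoyl azolium, to which the 7-phenoxide adds through its only free ortho carbon C8 (1,2-addition and [3,3] shift, or direct conjugate addition) before O7 lactonises and releases the catalyst, a formal [3+3] annulation established for naphthols, electron-rich phenols and vinylogous acids; the aminoindanol backbone shields one face of the acyl azolium so that the benzylic centre should form as (R) under catalyst control, and under carbonate the substrate is present as its 7-phenoxide, a vinylogous carboxylate that should not enolise at C3.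

Step 6
Reactants: 9 the iodo lactone from step 5; 10 tributyl(3-methylbut-2-en-1-yl)stannane
Product: 11 (2S,3R,10R)-5-hydroxy-2,3-dimethyl-6-(3-methylbut-2-en-1-yl)-10-phenyl-2,3,9,10-tetrahydro-4H,8H-pyrano[2,3-f]chromene-4,8-dione
Conditions: 10 (1.5 equiv), Pd2(dba)3 (2.5 mol%), P(2-furyl)3 (10 mol%), DMF, 55 °C, Ar
Reagents that add atoms: none
Why: Stille coupling: oxidative addition of zerovalent palladium into the C6–iodine bond, transmetalation with the allylic stannane and reductive elimination at the unsubstituted terminus of the prenyl ligand should give the linear 3-methylbut-2-enyl group under neutral conditions at 55 °C, which spares the lactone, the cis C2/C3 pair and the benzylic centre.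

Step 7
Reactants: 11 the prenyl lactone from step 6
Product: 13 (R)-3-[(2S,3R)-5-hydroxy-7-methoxy-2,3-dimethyl-6-(3-methylbut-2-en-1-yl)-4-oxochroman-8-yl]-3-phenylpropanoic acid, via ring-opened hydroxy acid 12 (not isolated)
Conditions: LiOH·H2O (2.1 equiv), THF/H2O 2:1, 0 °C, 30 min; NaHCO3 (2 equiv), (CH3O)2SO2 (1.5 equiv), 0 → 15 °C, 4 h; 1 M HCl to pH 4, 0 °C (any unmethylated 12 recloses to 11 and is recycled)
Reagents that add atoms: lithium hydroxide, [Li+].[OH-]; dimethyl sulfate, COS(=O)(=O)OC
Why: Hydroxide opens the aryl lactone to the carboxylate and the 7-phenoxide, which dimethyl sulfate should methylate on oxygen in the buffered aqueous medium while the chelated 5-OH (not ionised at pH 8–9) and the carboxylate stay free, the classical conversion of a dihydrocoumarin into a 3-(2-methoxyaryl)propanoic acid; the 7-phenoxide keeps the chromanone from enolising during the basic phase, so C2, C3 and the benzylic centre should be retained.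

**Compound list**

1 | tert-butyl (R)-3-hydroxybutanoate | C[C@@H](O)CC(=O)OC(C)(C)C | starting material
2 | tert-butyl (2R,3R)-3-hydroxy-2-methylbutanoate | C[C@@H](O)[C@@H](C)C(=O)OC(C)(C)C | intermediate
3 | phloroglucinol (benzene-1,3,5-triol) | Oc1cc(O)cc(O)c1 | starting material
4 | tert-butyl (2R,3S)-3-(3,5-dihydroxyphenoxy)-2-methylbutanoate | C[C@H](Oc1cc(O)cc(O)c1)[C@@H](C)C(=O)OC(C)(C)C | intermediate
5 | (2R,3S)-3-(3,5-dihydroxyphenoxy)-2-methylbutanoic acid | C[C@H](Oc1cc(O)cc(O)c1)[C@@H](C)C(=O)O | intermediate
6 | (2S,3R)-5,7-dihydroxy-2,3-dimethylchroman-4-one | O=C1c2c(O)cc(O)cc2O[C@@H](C)[C@H]1C | intermediate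
7 | (2S,3R)-5,7-dihydroxy-6-iodo-2,3-dimethylchroman-4-one | O=C1c2c(O)c(I)c(O)cc2O[C@@H](C)[C@H]1C | intermediate
8 | (E)-cinnamaldehyde | O=C/C=C/c1ccccc1 | starting material
9 | (2S,3R,10R)-5-hydroxy-6-iodo-2,3-dimethyl-10-phenyl-2,3,9,10-tetrahydro-4H,8H-pyrano[2,3-f]chromene-4,8-dione | O=C1c2c(O)c(I)c3OC(=O)C[C@H](c4ccccc4)c3c2O[C@@H](C)[C@H]1C | intermediate
10 | tributyl(3-methylbut-2-en-1-yl)stannane | CCCC[Sn](CCCC)(CCCC)CC=C(C)C | starting material
11 | (2S,3R,10R)-5-hydroxy-2,3-dimethyl-6-(3-methylbut-2-en-1-yl)-10-phenyl-2,3,9,10-tetrahydro-4H,8H-pyrano[2,3-f]chromene-4,8-dione | O=C1c2c(O)c(CC=C(C)C)c3OC(=O)C[C@H](c4ccccc4)c3c2O[C@@H](C)[C@H]1C | intermediate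
12 | (R)-3-[(2S,3R)-5,7-dihydroxy-2,3-dimethyl-6-(3-methylbut-2-en-1-yl)-4-oxochroman-8-yl]-3-phenylpropanoic acid | O=C1c2c(O)c(CC=C(C)C)c(O)c([C@H](CC(=O)O)c3ccccc3)c2O[C@@H](C)[C@H]1C | intermediate
13 | (R)-3-[(2S,3R)-5-hydroxy-7-methoxy-2,3-dimethyl-6-(3-methylbut-2-en-1-yl)-4-oxochroman-8-yl]-3-phenylpropanoic acid | COc1c(CC=C(C)C)c(O)c2c(c1[C@H](CC(=O)O)c1ccccc1)O[C@@H](C)[C@@H](C)C2=O | target

**Step count**

Total steps: 7. Longest linear sequence: 7 steps (1 → 2 → 4 → 6 → 7 → 9 → 11 → 13).

**Steps most likely to fail**

1. Step 5 (carbene-catalysed annulation). The acyl-conjugated, iodine-flanked phenoxide is a weaker carbon nucleophile than the phenols for which the annulation is established, so carbon–carbon bond formation may be slow, O-acylation may stop without rearrangement, or the facial selectivity may be low; prolonged contact with base could also epimerise C3. Fallback, setting out from 7 and returning at 9: 7 would be condensed with benzaldehyde and Meldrum's acid (2,2-dimethyl-1,3-dioxane-4,6-dione) in MeCN with catalytic pyridine at 60 °C. Knoevenagel condensation, conjugate addition of C8 and lactonisation with loss of acetone and CO2 should give 9 together with its C10 epimer (2S,3R,10S)-5-hydroxy-6-iodo-2,3-dimethyl-10-phenyl-2,3,9,10-tetrahydro-4H,8H-pyrano[2,3-f]chromene-4,8-dione F1. Because the chromanone is enantiopure the two are diastereomers, to be separated by chromatography or crystallisation, and 9 goes on to step 6.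

2. Step 4 (iodination). Iodine may attack C8 instead of C6, or both carbons may be iodinated. Fallback, setting out from 4 and returning at 11: the C6 substituent would be placed before ring closure, where the ring is still symmetric.
   - 4 would be iodinated (iodine, NaHCO3, aqueous THF) at the carbon between its two equivalent hydroxyls to tert-butyl (2R,3S)-3-(3,5-dihydroxy-4-iodophenoxy)-2-methylbutanoate F2.
   - Coupling with allyltributylstannane (Pd(PPh3)4, DMF, 80 °C) would give the acid-stable allyl compound tert-butyl (2R,3S)-3-[3,5-dihydroxy-4-(prop-2-en-1-yl)phenoxy]-2-methylbutanoate F3.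
   - Cleavage and cyclisation as in step 3 would lead through (2R,3S)-3-[3,5-dihydroxy-4-(prop-2-en-1-yl)phenoxy]-2-methylbutanoic acid F4 to (2S,3R)-5,7-dihydroxy-2,3-dimethyl-6-(prop-2-en-1-yl)chroman-4-one F5.
   - Annulation with 8 as in step 5 would give (2S,3R,10R)-5-hydroxy-2,3-dimethyl-10-phenyl-6-(prop-2-en-1-yl)-2,3,9,10-tetrahydro-4H,8H-pyrano[2,3-f]chromene-4,8-dione F6.
   - Cross-metathesis with 2-methylbut-2-ene (second-generation Grubbs catalyst, CH2Cl2, 40 °C) would turn allyl into prenyl and give 11.

3. Step 3 (key acylation). The strongly acidic medium may epimerise C3, or open and re-close the hydroxy-chromanone through the ortho-hydroxy enone, or the ring may be tert-butylated during ester cleavage. Fallback, setting out from 2 and returning at 6: Mitsunobu reaction of 2 with commercial 3,5-bis(benzyloxy)phenol would give tert-butyl (2R,3S)-3-[3,5-bis(benzyloxy)phenoxy]-2-methylbutanoate F7. CF3CO2H/Et3SiH at 0 °C would give (2R,3S)-3-[3,5-bis(benzyloxy)phenoxy]-2-methylbutanoic acid F8. The ether-activated ring should then close with (CF3CO)2O in CH2Cl2 at 0 °C, without a strong protic acid, to (2S,3R)-5,7-bis(benzyloxy)-2,3-dimethylchroman-4-one F9. Hydrogenolysis (H2, Pd/C, EtOAc) would give 6.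

Further compounds
F1 | step 5 | (2S,3R,10S)-5-hydroxy-6-iodo-2,3-dimethyl-10-phenyl-2,3,9,10-tetrahydro-4H,8H-pyrano[2,3-f]chromene-4,8-dione | O=C1c2c(O)c(I)c3OC(=O)C[C@@H](c4ccccc4)c3c2O[C@@H](C)[C@H]1C
F2 | step 4 | tert-butyl (2R,3S)-3-(3,5-dihydroxy-4-iodophenoxy)-2-methylbutanoate | C[C@H](Oc1cc(O)c(I)c(O)c1)[C@@H](C)C(=O)OC(C)(C)C
F3 | step 4 | tert-butyl (2R,3S)-3-[3,5-dihydroxy-4-(prop-2-en-1-yl)phenoxy]-2-methylbutanoate | C[C@H](Oc1cc(O)c(CC=C)c(O)c1)[C@@H](C)C(=O)OC(C)(C)C
F4 | step 4 | (2R,3S)-3-[3,5-dihydroxy-4-(prop-2-en-1-yl)phenoxy]-2-methylbutanoic acid | C[C@H](Oc1cc(O)c(CC=C)c(O)c1)[C@@H](C)C(=O)O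
F5 | step 4 | (2S,3R)-5,7-dihydroxy-2,3-dimethyl-6-(prop-2-en-1-yl)chroman-4-one | O=C1c2c(O)c(CC=C)c(O)cc2O[C@@H](C)[C@H]1C
F6 | step 4 | (2S,3R,10R)-5-hydroxy-2,3-dimethyl-10-phenyl-6-(prop-2-en-1-yl)-2,3,9,10-tetrahydro-4H,8H-pyrano[2,3-f]chromene-4,8-dione | O=C1c2c(O)c(CC=C)c3OC(=O)C[C@H](c4ccccc4)c3c2O[C@@H](C)[C@H]1C
F7 | step 3 | tert-butyl (2R,3S)-3-[3,5-bis(benzyloxy)phenoxy]-2-methylbutanoate | C[C@H](Oc1cc(OCc2ccccc2)cc(OCc2ccccc2)c1)[C@@H](C)C(=O)OC(C)(C)C
F8 | step 3 | (2R,3S)-3-[3,5-bis(benzyloxy)phenoxy]-2-methylbutanoic acid | C[C@H](Oc1cc(OCc2ccccc2)cc(OCc2ccccc2)c1)[C@@H](C)C(=O)O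
F9 | step 3 | (2S,3R)-5,7-bis(benzyloxy)-2,3-dimethylchroman-4-one | O=C1c2c(OCc3ccccc3)cc(OCc3ccccc3)cc2O[C@@H](C)[C@H]1C
A1 | direct plan | (R)-5,7-dimethoxy-4-phenylchroman-2-one | O=C1C[C@H](c2ccccc2)c2c(OC)cc(OC)cc2O1
A2 | direct plan | (R)-7-hydroxy-5-methoxy-8-[(E)-2-methylbut-2-enoyl]-4-phenylchroman-2-one | O=C1C[C@H](c2ccccc2)c2c(OC)cc(O)c(C(=O)/C(C)=C/C)c2O1
A3 | direct plan | (R)-5-methoxy-7-[(2-methylbut-3-en-2-yl)oxy]-8-[(E)-2-methylbut-2-enoyl]-4-phenylchroman-2-one | O=C1C[C@H](c2ccccc2)c2c(OC)cc(OC(C)(C)C=C)c(C(=O)/C(C)=C/C)c2O1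
A4 | direct plan | (R)-3-{(2S,3R)-7-methoxy-2,3-dimethyl-5-[(2-methylbut-3-en-2-yl)oxy]-4-oxochroman-8-yl}-3-phenylpropanoic acid | COc1cc(OC(C)(C)C=C)c2c(c1[C@H](CC(=O)O)c1ccccc1)O[C@@H](C)[C@@H](C)C2=O
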